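**Plan**
- Retrosynthesis: after removal of two phenolic silyl ethers, the C2–C3 and C4–C4a bonds of the pyran ring are cut together. This gives an O-(3-methoxyphenyl) oxocarbenium ion of 2,4-dimethoxybenzaldehyde (stored as a methyl aryl acetal) and a (1E,3E)-1,5-diarylpenta-1,3-diene, itself cut at its benzyl-side alkene into a tyrosol-derived tetrazolyl sulfone and a 4-silyloxycinnamaldehyde.
- Enabling feature: ring atoms C4a=C8a–O1=C2 (two carbons of ring A, the ether oxygen, the aryl-bearing C2) form a cationic 2-oxadiene. C3 and C4, with their benzyl and styryl groups, are the benzyl-side E alkene of the pentadiene, whose other alkene survives as the C4 styryl group.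
- Forward: three short branches (acetal, sulfone, enal), Julia–Kocienski union to the diene, annulation that closes the pyran ring (the only ring made), then desilylation.
- Stereochemistry: C2, C3 and C4 all arise in the annulation. The absolute sense comes from a chiral counteranion, the 2,3-trans-3,4-trans array from the E alkene and an all-equatorial chair closure, and the styryl E geometry from the (E,E)-diene.

Key step: step 9

Assumption: the goal is the (2R,3R,4R) enantiomer as drawn; which antipode of the chiral acid delivers it cannot be predicted and is to be fixed by a trial run, both antipodes being accessible.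

**Step 1**
Reactants: 1 2,4-dimethoxybenzaldehyde
Product: 2 1-(dimethoxymethyl)-2,4-dimethoxybenzene
Conditions: HC(OMe)3 (neat), p-TsOH·H2O (cat.), rt; Et3N quench
Reagents that add atoms: trimethyl orthoformate, COC(OC)OC
Why: Acid-catalysed acetalisation in which the orthoester is both methoxy donor and water scavenger should convert the electron-rich aldehyde cleanly, the basic quench protecting the labile acetal.

**Step 2**
Reactants: 2 1-(dimethoxymethyl)-2,4-dimethoxybenzene; 3 3-methoxyphenol
Product: 5 1-[methoxy(3-methoxyphenoxy)methyl]-2,4-dimethoxybenzene (racemic), via α-chloro ether 4 (not isolated)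
Conditions: AcCl, ZnBr2 (cat.), toluene, 0 °C → rt; then 3, iPr2NEt, CH2Cl2, 0 °C → rt; Et3N-deactivated silica
Reagents that add atoms: none
Why: Acetal–acyl chloride exchange gives the α-chloro ether, which should O-alkylate the phenol under amine base as in MOM-type protection of phenols (substitution at an α-halo ether), the medium staying basic so that the acid-labile mixed acetal persists.

**Step 3**
Reactants: 6 tyrosol
Product: 7 4-{2-[(1-phenyl-1H-tetrazol-5-yl)sulfanyl]ethyl}phenol
Conditions: 1-phenyl-1H-tetrazole-5-thiol, PPh3, DIAD, THF, 0 °C → rt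
Reagents that add atoms: 1-phenyl-1H-tetrazole-5-thiol, Sc1nnnn1-c1ccccc1
Why: Mitsunobu thioetherification of the primary alcohol, in which the tetrazolethiol is far more acidic than the phenol and should therefore be the only pronucleophile engaged.

**Step 4**
Reactants: 7 4-{2-[(1-phenyl-1H-tetrazol-5-yl)sulfanyl]ethyl}phenol
Product: 8 1-phenyl-5-({2-[4-(triisopropylsilyloxy)phenyl]ethyl}sulfanyl)-1H-tetrazole
Conditions: TIPSCl, imidazole, DMF, rt
Reagents that add atoms: triisopropylsilyl chloride, CC(C)[Si](Cl)(C(C)C)C(C)C
Why: Imidazole-promoted silylation of the only hydroxyl group installs an aryl silyl ether that tolerates oxidation, strong amide base and acid catalysis and keeps the ring electron-rich.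

**Step 5**
Reactants: 8 1-phenyl-5-({2-[4-(triisopropylsilyloxy)phenyl]ethyl}sulfanyl)-1H-tetrazole
Product: 9 1-phenyl-5-({2-[4-(triisopropylsilyloxy)phenyl]ethyl}sulfonyl)-1H-tetrazole
Conditions: (NH4)6Mo7O24·4H2O (cat.), 30% H2O2, EtOH, 0 °C → rt
Reagents that add atoms: hydrogen peroxide, OO
Why: Molybdate-catalysed peroxide oxidation of sulfide to sulfone is the standard entry to Julia–Kocienski reagents and should leave the aryl silyl ether and the tetrazole untouched.

**Step 6**
Reactants: 10 4-hydroxybenzaldehyde
Product: 11 4-(triisopropylsilyloxy)benzaldehyde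
Conditions: TIPSCl, imidazole, DMF, rt
Reagents that add atoms: triisopropylsilyl chloride, CC(C)[Si](Cl)(C(C)C)C(C)C
Why: Straightforward phenol silylation, chosen so that both phenols of the target carry the same fluoride-labile group.

**Step 7**
Reactants: 11 4-(triisopropylsilyloxy)benzaldehyde
Product: 12 (E)-3-[4-(triisopropylsilyloxy)phenyl]prop-2-enal
Conditions: Ph3P=CHCHO (1.1 equiv), toluene, 80 °C
Reagents that add atoms: (triphenylphosphoranylidene)acetaldehyde, O=CC=P(c1ccccc1)(c1ccccc1)c1ccccc1
Why: Wittig olefination with the stabilised formylmethylene ylide should give the E enal directly, a small excess of ylide and moderate temperature limiting a second homologation.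

**Step 8**
Reactants: 9 1-phenyl-5-({2-[4-(triisopropylsilyloxy)phenyl]ethyl}sulfonyl)-1H-tetrazole; 12 (E)-3-[4-(triisopropylsilyloxy)phenyl]prop-2-enal
Product: 13 (1E,3E)-1,5-bis[4-(triisopropylsilyloxy)phenyl]penta-1,3-diene
Conditions: KHMDS added to 9 + 12 (Barbier mode), DME, −60 °C → rt; aq. NH4Cl
Reagents that add atoms: none
Why: Julia–Kocienski olefination of the potassium-metallated phenyltetrazolyl sulfone with a non-enolisable enal (addition, Smiles rearrangement, loss of SO2 and tetrazolone) should form the new alkene mainly E while the existing E alkene is untouched, and Barbier addition keeps the lifetime of the metallated sulfone short.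

**Step 9**
Reactants: 5 1-[methoxy(3-methoxyphenoxy)methyl]-2,4-dimethoxybenzene; 13 (1E,3E)-1,5-bis[4-(triisopropylsilyloxy)phenyl]penta-1,3-diene
Product: 16 caraganin C bis(triisopropylsilyl) ether, via aryl oxocarbenium ion 14 (not isolated), via allyl cation 15 (not isolated)
Conditions: chiral IDPi Brønsted acid (BINOL-based imidodiphosphorimidate, N-triflyl core, 3,3′-diaryl; 5 mol %), 5 Å MS, toluene, −60 °C, slow addition of 5 to 13 and catalyst
Reagents that add atoms: none
Why: Proposed new method: the confined chiral acid protonates the methoxy oxygen of 5 and expels methanol (taken up by the sieves) to leave the O-aryl oxocarbenium ion 14 as a tight ion pair with the chiral anion; the benzyl-bearing terminus of 13 then adds to C2 to give the 4-silyloxyphenyl-stabilised allyl cation 15, whose proximal terminus is captured by ring A at the carbon ortho to the ether oxygen and para to methoxy, and proton loss rearomatises ring A and returns the acid. The closest known chemistry is the racemic Lewis-acid oxa-Povarov annulation of aryl oxocarbenium ions with styrenes and simple alkenes, together with chiral-counteranion control of additions to oxocarbenium ions, whereas neither an enantioselective version nor a 1,3-diene partner is established. The pyran ring closes as a six-membered intramolecular Friedel–Crafts alkylation (6-exo at the allyl cation, the arene C8a=C4a bond endocyclic), so the overall event is a stepwise polar [4+2] with inverse electron demand. C2 is set by the face of 14 that the counteranion leaves open, the C2/C3 relationship by the approach that keeps the C2 aryl and C3 benzyl groups equatorial in the incipient chair, and C4 by closure of that chair with the styryl group equatorial, which amounts to suprafacial addition across the E alkene (3,4-trans, 2,4-cis); because the first C–C bond can form reversibly, mismatched adducts can revert before the irreversible arylation. The step needs ionisation by loss of methanol and not of the phenol (the methoxy oxygen is the more basic one, methanol is removed by the sieves, and only the aryl oxocarbenium ion can end in the irreversible ring closure), attack at the diene terminus that leaves the most delocalised cation, ring closure para to the ring-A methoxy group, and retention of the distal E alkene, which the W-shaped allyl cation from the s-trans (E,E)-diene secures. The stereocentre of racemic 5 is erased on ionisation, and the silyl and methyl ethers should be inert to catalytic acid at low temperature.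

**Step 10**
Reactants: 16 caraganin C bis(triisopropylsilyl) ether
Product: 17 caraganin C
Conditions: TBAF, AcOH, THF, 0 °C
Reagents that add atoms: none
Why: Fluoride-induced cleavage of the two aryl silyl ethers, buffered with acetic acid so that the oxidation-prone 4-hydroxystyryl phenolate is not left free, should release the target without touching the three stereocentres or the E alkene.

**Compound list**
1 | 2,4-dimethoxybenzaldehyde | COc1ccc(C=O)c(OC)c1 | starting material
2 | 1-(dimethoxymethyl)-2,4-dimethoxybenzene | COC(OC)c1ccc(OC)cc1OC | intermediate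
3 | 3-methoxyphenol | COc1cccc(O)c1 | starting material
4 | 1-[chloro(methoxy)methyl]-2,4-dimethoxybenzene (racemic α-chloro ether, not isolated) | COC(Cl)c1ccc(OC)cc1OC | intermediate
5 | 1-[methoxy(3-methoxyphenoxy)methyl]-2,4-dimethoxybenzene (racemic mixed acetal) | COC(Oc1cccc(OC)c1)c1ccc(OC)cc1OC | intermediate
6 | tyrosol, 4-(2-hydroxyethyl)phenol | OCCc1ccc(O)cc1 | starting material
7 | 4-{2-[(1-phenyl-1H-tetrazol-5-yl)sulfanyl]ethyl}phenol | Oc1ccc(CCSc2nnnn2-c2ccccc2)cc1 | intermediate
8 | 1-phenyl-5-({2-[4-(triisopropylsilyloxy)phenyl]ethyl}sulfanyl)-1H-tetrazole | CC(C)[Si](Oc1ccc(CCSc2nnnn2-c2ccccc2)cc1)(C(C)C)C(C)C | intermediate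
9 | 1-phenyl-5-({2-[4-(triisopropylsilyloxy)phenyl]ethyl}sulfonyl)-1H-tetrazole | CC(C)[Si](Oc1ccc(CCS(=O)(=O)c2nnnn2-c2ccccc2)cc1)(C(C)C)C(C)C | intermediate
10 | 4-hydroxybenzaldehyde | O=Cc1ccc(O)cc1 | starting material
11 | 4-(triisopropylsilyloxy)benzaldehyde | CC(C)[Si](Oc1ccc(C=O)cc1)(C(C)C)C(C)C | intermediate
12 | (E)-3-[4-(triisopropylsilyloxy)phenyl]prop-2-enal | CC(C)[Si](Oc1ccc(/C=C/C=O)cc1)(C(C)C)C(C)C | intermediate
13 | (1E,3E)-1,5-bis[4-(triisopropylsilyloxy)phenyl]penta-1,3-diene | C(/C=C/C=C/c1ccc(O[Si](C(C)C)(C(C)C)C(C)C)cc1)c1ccc(O[Si](C(C)C)(C(C)C)C(C)C)cc1 | intermediate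
14 | (E)-[(2,4-dimethoxyphenyl)methylidene](3-methoxyphenyl)oxonium, ion-paired with the chiral anion (not isolated) | COc1cccc(/[O+]=C/c2ccc(OC)cc2OC)c1 | intermediate
15 | (1R,2S)-configured allyl cation from C2–C3 bond formation, drawn with the charge at the future C4 (not isolated) | COc1cccc(O[C@@H](c2ccc(OC)cc2OC)[C@H](Cc2ccc(O[Si](C(C)C)(C(C)C)C(C)C)cc2)[CH+]/C=C/c2ccc(O[Si](C(C)C)(C(C)C)C(C)C)cc2)c1 | intermediate
16 | caraganin C bis(triisopropylsilyl) ether, (2R,3R,4R)-2-(2,4-dimethoxyphenyl)-7-methoxy-3-[4-(triisopropylsilyloxy)benzyl]-4-{(E)-2-[4-(triisopropylsilyloxy)phenyl]ethenyl}chroman | COc1ccc2c(c1)O[C@@H](c1ccc(OC)cc1OC)[C@H](Cc1ccc(O[Si](C(C)C)(C(C)C)C(C)C)cc1)[C@H]2/C=C/c1ccc(O[Si](C(C)C)(C(C)C)C(C)C)cc1 | intermediate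
17 | caraganin C, (2R,3R,4R)-2-(2,4-dimethoxyphenyl)-3-(4-hydroxybenzyl)-4-[(E)-2-(4-hydroxyphenyl)ethenyl]-7-methoxychroman | COc1ccc2c(c1)O[C@@H](c1ccc(OC)cc1OC)[C@H](Cc1ccc(O)cc1)[C@H]2/C=C/c1ccc(O)cc1 | target

**Totals and risks**
Total step count: 10. Longest linear sequence: 6 steps (tyrosol, steps 3, 4, 5, 8, 9, 10).

Steps most likely to fail:

1. Step 9. The acetal may ionise by loss of the phenol instead of methanol, the diene may oligomerise cationically, and the counteranion may discriminate poorly between the faces of the oxocarbenium ion. The fallback sets out from 5 and 13 and returns at 16. The two are combined with SnCl4 in CH2Cl2 at −78 °C, the established racemic Lewis-acid oxa-Povarov annulation, which should give the all-trans chroman as a racemate, that is 16 together with its mirror image, (2S,3S,4S)-caraganin C bis(triisopropylsilyl) ether F1. The enantiomers are then separated by preparative chromatography on a chiral stationary phase, and the (2R,3R,4R) fraction is identified after desilylation by chiroptical comparison with the natural product.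

2. Step 2. The very stabilised α-chloro ether may collapse to aldehyde and chloromethane before it is intercepted, or may alkylate the electron-rich phenol at carbon. The fallback sets out from 2 and 3 and returns at 5. Acetal 2 is treated with Et3SiOTf and 2,4,6-collidine in CH2Cl2 at 0 °C to form the pyridinium-type salt 1-[(2,4-dimethoxyphenyl)(methoxy)methyl]-2,4,6-trimethylpyridinium triflate F2. Phenol 3 then displaces collidine from F2 under these buffered, non-acidic conditions to give the mixed acetal 5.

3. Step 8. The E selectivity at the new alkene may erode with a conjugated aldehyde, and the metallated sulfone may be lost by base-induced elimination of sulfinate to a styrene. The fallback sets out from 11 and 12 and returns at 13 by a stereospecific cross-coupling.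
   - Boron-Wittig olefination of 12 with lithiated bis(pinacolatoboryl)methane (LiTMP, THF, −78 °C) should give 2-{(1E,3E)-4-[4-(triisopropylsilyloxy)phenyl]buta-1,3-dien-1-yl}-4,4,5,5-tetramethyl-1,3,2-dioxaborolane F3.
   - Aldehyde 11 is reduced with NaBH4 in MeOH to [4-(triisopropylsilyloxy)phenyl]methanol F4.
   - F4 is converted under Appel conditions (CBr4, PPh3, CH2Cl2, 0 °C) into 4-(triisopropylsilyloxy)benzyl bromide F5.
   - Suzuki–Miyaura coupling of F3 with F5 (Pd(dppf)Cl2, K3PO4, THF/H2O, 60 °C) forms the sp2–sp3 bond with retention of both alkene geometries and delivers 13.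

**Further compounds**
F1 | step 9 | (2S,3S,4S)-caraganin C bis(triisopropylsilyl) ether (mirror image of 16) | COc1ccc2c(c1)O[C@H](c1ccc(OC)cc1OC)[C@@H](Cc1ccc(O[Si](C(C)C)(C(C)C)C(C)C)cc1)[C@@H]2/C=C/c1ccc(O[Si](C(C)C)(C(C)C)C(C)C)cc1
F2 | step 2 | 1-[(2,4-dimethoxyphenyl)(methoxy)methyl]-2,4,6-trimethylpyridinium triflate | COC(c1ccc(OC)cc1OC)[n+]1c(C)cc(C)cc1C.[O-]S(=O)(=O)C(F)(F)F
F3 | step 8 | 2-{(1E,3E)-4-[4-(triisopropylsilyloxy)phenyl]buta-1,3-dien-1-yl}-4,4,5,5-tetramethyl-1,3,2-dioxaborolane | CC(C)[Si](Oc1ccc(/C=C/C=C/B2OC(C)(C)C(C)(C)O2)cc1)(C(C)C)C(C)C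
F4 | step 8 | [4-(triisopropylsilyloxy)phenyl]methanol | CC(C)[Si](Oc1ccc(CO)cc1)(C(C)C)C(C)C
F5 | step 8 | 4-(triisopropylsilyloxy)benzyl bromide | CC(C)[Si](Oc1ccc(CBr)cc1)(C(C)C)C(C)C
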